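**Retrosynthetic overview**

Numbering: C1 (CH–O-anisoyl), C2=C3(CH3), C4, C5, C6 (C–OH), C7 (CH–iPr), C8, C9 (C=O), C10 (C–CH3); ring B (seven-membered) = C1–C6 plus C10, ring A (five-membered) = C6–C10.
Feature: in ring A the tertiary C6 hydroxyl and the C9 ketone are 1,4-related across the quaternary C10, the pattern released by a cyclopentadiene 1,4-endoperoxide. The C6–O and C9=O bonds are therefore cut back to the ring A diene C6=C7–C8=C9 plus O2; the C7 isopropyl and the C1 ester are added afterwards to the C7=C8 enone.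
The diene is traced to the C6=C7–C8(=O) cyclopentenone (enol triflate, then reduction), and ring A to a Wacker/aldol annulation of a C10 allyl group onto the C6 ketone of ring B.
Ring B is bought as cycloheptane-1,3-dione (carbonyls = C1 and C6, C10 between them): C10 methylation and allylation, CBS desymmetrisation (fixes C10), enone and C3 methyl built on the C1 ketone, CBS reduction (fixes C1).
Ring order: ring B (from the start), then ring A (aldol), then a transient peroxide bridge over ring A that is opened in the same step.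

Key step: step 14

Remark: C10 is set by desymmetrising the achiral 2,2-disubstituted dione, because allylation of an unsymmetrical ene-dione enolate would have to distinguish two nearly identical carbonyl flanks; it is assumed that the CBS reduction of the seven-membered dione follows the sense known for five- and six-membered 2,2-disubstituted 1,3-diones (hydride anti to the larger C10 substituent).

**Route**

Step 1
Reactants: 1 cycloheptane-1,3-dione
Product: 2 2-methylcycloheptane-1,3-dione
Conditions: MeI, K2CO3, acetone, 50 °C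
Reagents that add atoms: iodomethane, CI
Why: C-alkylation (SN2) of the doubly stabilised dione enolate puts the future angular methyl on C10.

Step 2
Reactants: 2 2-methylcycloheptane-1,3-dione; 3 allyl acetate
Product: 4 2-allyl-2-methylcycloheptane-1,3-dione
Conditions: Pd(PPh3)4 (2 mol %), DBU, THF, rt to 50 °C
Reagents that add atoms: none
Why: Tsuji–Trost allylation: the soft dione enolate attacks the π-allylpalladium complex at carbon, making C10 quaternary while the molecule stays achiral with C1 and C6 as enantiotopic carbonyls.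

Step 3
Reactants: 4 2-allyl-2-methylcycloheptane-1,3-dione
Product: 5 (2S,3S)-2-allyl-3-hydroxy-2-methylcycloheptan-1-one (hydroxyl on C6, cis to the allyl group; the remaining ketone is C1)
Conditions: (R)-2-methyl-CBS-oxazaborolidine (20 mol %), catecholborane (1.1 equiv), toluene, −78 °C; H2O, aq. Na2CO3 wash; chromatographic removal of the trans isomer
Reagents that add atoms: none
Why: CBS reduction used as an enantiotopic-group-selective desymmetrisation: the (R)-catalyst imposes S at the new C6 carbinol (quaternary C10 as the large group) and hydride enters on the C10-methyl face, anti to allyl, so only one carbonyl reacts and C10 becomes S; the trans isomer, which would carry the opposite C10 configuration, must be removed because the C6 carbinol is later oxidised.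

Step 4
Reactants: 5 (2S,3S)-2-allyl-3-hydroxy-2-methylcycloheptan-1-one
Product: 8 (6S,7S)-7-allyl-7-methyl-6-(triethylsilyloxy)cyclohept-2-en-1-one, via bis(triethylsilyl) enol ether 6 (not isolated), via α-phenylselanyl ketone 7 (not isolated)
Conditions: TESOTf (2.4 equiv), Et3N, CH2Cl2, 0 °C; then PhSeCl, CH2Cl2, −78 °C; then 30% H2O2, pyridine, CH2Cl2, 0 °C to rt
Reagents that add atoms: triethylsilyl trifluoromethanesulfonate, CC[Si](CC)(CC)OS(=O)(=O)C(F)(F)F
Why: Soft enolisation with the silyl triflate silylates the C6 hydroxyl and the only enolisable side (C2) of the C1 ketone, and α-selenenylation followed by selenoxide syn-elimination gives the C2=C3 enone regiospecifically, so the two flanks of C10 become constitutionally different; the C2 selenide centre is transient.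

Step 5
Reactants: 8 (6S,7S)-7-allyl-7-methyl-6-(triethylsilyloxy)cyclohept-2-en-1-one
Product: 11 (6S,7S)-7-allyl-3,7-dimethyl-6-(triethylsilyloxy)cyclohept-2-en-1-one, via lithium enolate 9 (not isolated), via α-phenylselanyl β-methyl ketone 10 (not isolated)
Conditions: Me2CuLi (from MeLi and CuI), Et2O, −78 °C; then PhSeBr, THF, −78 to 0 °C; then 30% H2O2, pyridine, CH2Cl2, 0 °C to rt
Reagents that add atoms: lithium dimethylcuprate, [Li+].C[Cu-]C
Why: Conjugate addition of the Gilman cuprate puts the methyl on C3, the enolate is selenenylated at C2 trans to that methyl, and selenoxide syn-elimination across the cis C3–H regenerates C2=C3 (conjugate addition followed by selenoxide elimination), so the C3 stereocentre is only transient.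

Step 6
Reactants: 11 (6S,7S)-7-allyl-3,7-dimethyl-6-(triethylsilyloxy)cyclohept-2-en-1-one
Product: 12 (1R,6S,7R)-7-allyl-3,7-dimethyl-6-(triethylsilyloxy)cyclohept-2-en-1-ol (C1 hydroxyl cis to the allyl group)
Conditions: (S)-2-methyl-CBS-oxazaborolidine (20 mol %), catecholborane, toluene, −78 °C; H2O, aq. Na2CO3 wash
Reagents that add atoms: none
Why: CBS reduction of the enone: with the quaternary C10 as the large group the (S)-catalyst delivers hydride to C1 from the C10-methyl face, which is also the open face anti to the allyl group and the C6 silyl ether, setting C1 as R.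

Step 7
Reactants: 12 (1R,6S,7R)-7-allyl-3,7-dimethyl-6-(triethylsilyloxy)cyclohept-2-en-1-ol
Product: 13 tert-butyl{[(1R,6S,7S)-7-allyl-3,7-dimethyl-6-(triethylsilyloxy)cyclohept-2-en-1-yl]oxy}dimethylsilane
Conditions: TBSOTf, 2,6-lutidine, CH2Cl2, −78 to 0 °C
Reagents that add atoms: tert-butyldimethylsilyl trifluoromethanesulfonate, CC(C)(C)[Si](C)(C)OS(=O)(=O)C(F)(F)F
Why: Silylation of the hindered allylic alcohol with a silyl triflate and a hindered pyridine base gives the robust C1 ether that is carried to the last steps.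

Step 8
Reactants: 13 tert-butyl{[(1R,6S,7S)-7-allyl-3,7-dimethyl-6-(triethylsilyloxy)cyclohept-2-en-1-yl]oxy}dimethylsilane
Product: 14 (1S,2S,3R)-2-allyl-3-[(tert-butyldimethylsilyl)oxy]-2,5-dimethylcyclohept-4-en-1-ol
Conditions: PPTS (cat.), MeOH/CH2Cl2, 0 °C to rt
Reagents that add atoms: none
Why: Acid-catalysed methanolysis removes the triethylsilyl ether selectively, since it is cleaved far faster than the bulkier tert-butyldimethylsilyl ether.

Step 9
Reactants: 14 (1S,2S,3R)-2-allyl-3-[(tert-butyldimethylsilyl)oxy]-2,5-dimethylcyclohept-4-en-1-ol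
Product: 15 (2R,3R)-2-allyl-3-[(tert-butyldimethylsilyl)oxy]-2,5-dimethylcyclohept-4-en-1-one
Conditions: Dess–Martin periodinane, CH2Cl2, 0 °C to rt
Reagents that add atoms: none
Why: Dess–Martin oxidation converts the C6 carbinol, whose only task was to differentiate the two carbonyls, into the C6 ketone under near-neutral conditions that leave both alkenes and the silyl ether untouched.

Step 10
Reactants: 15 (2R,3R)-2-allyl-3-[(tert-butyldimethylsilyl)oxy]-2,5-dimethylcyclohept-4-en-1-one
Product: 16 (2R,3R)-3-[(tert-butyldimethylsilyl)oxy]-2,5-dimethyl-2-(2-oxopropyl)cyclohept-4-en-1-one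
Conditions: PdCl2 (10 mol %), p-benzoquinone (1.2 equiv), DMF/H2O 7:1, rt
Reagents that add atoms: water, O
Why: Tsuji–Wacker oxidation (Markovnikov hydroxypalladation, β-hydride elimination, benzoquinone reoxidation) turns the terminal allyl alkene into the methyl ketone, while the trisubstituted C2=C3 alkene does not react.

Step 11
Reactants: 16 (2R,3R)-3-[(tert-butyldimethylsilyl)oxy]-2,5-dimethyl-2-(2-oxopropyl)cyclohept-4-en-1-one
Product: 17 (8R,8aS)-8-[(tert-butyldimethylsilyl)oxy]-6,8a-dimethyl-4,5,8,8a-tetrahydroazulen-2(1H)-one (route numbering: C6=C7–C8(=O) enone in ring A)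
Conditions: KOH, EtOH, 60 °C
Reagents that add atoms: none
Why: Intramolecular aldol condensation of the 1,4-diketone: the C7 methyl enolate adds to the C6 ketone and dehydration gives the conjugated C6=C7 enone of ring A, whereas the competing C5-enolate aldol leads only to a bridged ketol that cannot dehydrate and reverts, and the C1 silyloxy group cannot be eliminated because C10 carries no hydrogen.

Step 12
Reactants: 17 (8R,8aS)-8-[(tert-butyldimethylsilyl)oxy]-6,8a-dimethyl-4,5,8,8a-tetrahydroazulen-2(1H)-one
Product: 19 (8R,8aS)-8-[(tert-butyldimethylsilyl)oxy]-6,8a-dimethyl-4,5,8,8a-tetrahydroazulen-2-yl trifluoromethanesulfonate, via lithium dienolate 18 (not isolated)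
Conditions: LDA, THF, −78 °C; then PhNTf2, −78 to 0 °C
Reagents that add atoms: N-phenylbis(trifluoromethanesulfonimide), FC(F)(F)S(=O)(=O)N(c1ccccc1)S(=O)(=O)C(F)(F)F
Why: Kinetic deprotonation of the enone at the α′ carbon C9 gives the cross-conjugated dienolate, which is O-sulfonylated by PhNTf2 (enol triflate formation) to the 2-triflyloxy diene.

Step 13
Reactants: 19 (8R,8aS)-8-[(tert-butyldimethylsilyl)oxy]-6,8a-dimethyl-4,5,8,8a-tetrahydroazulen-2-yl trifluoromethanesulfonate
Product: 20 tert-butyl{[(8R,8aS)-6,8a-dimethyl-4,5,8,8a-tetrahydroazulen-8-yl]oxy}dimethylsilane (ring A diene C6=C7–C8=C9)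
Conditions: Pd(OAc)2 (5 mol %), PPh3 (10 mol %), HCO2H, Et3N, DMF, 60 °C
Reagents that add atoms: none
Why: Palladium-catalysed formate reduction of the enol triflate (oxidative addition to zerovalent palladium, formate-for-triflate exchange, loss of CO2, C–H reductive elimination) gives the diene, which cannot isomerise by hydrogen shift because C10 is quaternary.

Step 14
Reactants: 20 tert-butyl{[(8R,8aS)-6,8a-dimethyl-4,5,8,8a-tetrahydroazulen-8-yl]oxy}dimethylsilane; 21 dioxygen
Product: 23 (3aS,8R,8aR)-8-[(tert-butyldimethylsilyl)oxy]-3a-hydroxy-6,8a-dimethyl-3a,4,5,8a-tetrahydroazulen-1(8H)-one, via endoperoxide 22 (not isolated)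
Conditions: O2 (1 atm), tetraphenylporphyrin (0.5 mol %), visible light, CH2Cl2, −78 °C; then Et3N (1.5 equiv), −78 to 0 °C
Reagents that add atoms: none
Why: Sensitised irradiation generates singlet oxygen, which adds suprafacially in a [4+2] cycloaddition across C6 and C9 of the C6=C7–C8=C9 diene to give the 2,3-dioxabicyclo[2.2.1]hept-5-ene 22; the closest known reaction type is cyclopentadiene photooxygenation followed by Kornblum–DeLaMare rearrangement to a 4-hydroxycyclopent-2-enone. Triethylamine then removes the C9 hydrogen, the only hydrogen on a peroxide-bearing carbon, and the weak O–O bond breaks to give the C9 ketone and the C6 alkoxide, so the C6–O and C9=O bonds form regiospecifically. No ring persists from the step: the dioxabicycle closes in a concerted six-electron cycloaddition on one face of ring A and is opened again by the base-induced fragmentation. The new C6 stereocentre is controlled by C10: oxygen approaches the ring A face that carries the C10 methyl, because the other face is covered by the C1 branch of ring B with its silyloxy group, so the hydroxyl ends cis to the methyl (C6 S). The step needs facial selectivity (secured by C10), chemoselectivity for the diene over the ene reaction at the trisubstituted C2=C3 alkene (cyclopentadienes react far faster, and oxygen uptake is stopped at one equivalent at −78 °C), and a base-induced rather than thermal fate of the endoperoxide (amine added cold before warming).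

Step 15
Reactants: 23 (3aS,8R,8aR)-8-[(tert-butyldimethylsilyl)oxy]-3a-hydroxy-6,8a-dimethyl-3a,4,5,8a-tetrahydroazulen-1(8H)-one; 24 isopropylmagnesium chloride
Product: 25 (3R,3aS,8R,8aR)-8-[(tert-butyldimethylsilyl)oxy]-3a-hydroxy-6,8a-dimethyl-3-(propan-2-yl)-2,3,3a,4,5,8a-hexahydroazulen-1(8H)-one
Conditions: i-PrMgCl (3.5 equiv), THF, −78 to −20 °C; aq. NH4Cl
Reagents that add atoms: none
Why: Alkoxide-directed conjugate addition: the first equivalent deprotonates the C6 hydroxyl and the magnesium alkoxide delivers isopropyl to C7 on the oxygen-bearing face (1,4-addition to a 4-oxido enone), setting C7 as R with isopropyl cis to the hydroxyl, while the C9 carbonyl is screened from 1,2-attack by the quaternary C10.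

Step 16
Reactants: 25 (3R,3aS,8R,8aR)-8-[(tert-butyldimethylsilyl)oxy]-3a-hydroxy-6,8a-dimethyl-3-(propan-2-yl)-2,3,3a,4,5,8a-hexahydroazulen-1(8H)-one
Product: 26 (3R,3aS,8R,8aR)-3a,8-dihydroxy-6,8a-dimethyl-3-(propan-2-yl)-2,3,3a,4,5,8a-hexahydroazulen-1(8H)-one
Conditions: HF·pyridine, pyridine, THF, 0 °C to rt
Reagents that add atoms: none
Why: Fluoride-induced desilylation under buffered, non-basic conditions frees the C1 hydroxyl without exposing the two β-hydroxy ketone units to base that could trigger retro-aldol cleavage.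

Step 17
Reactants: 26 (3R,3aS,8R,8aR)-3a,8-dihydroxy-6,8a-dimethyl-3-(propan-2-yl)-2,3,3a,4,5,8a-hexahydroazulen-1(8H)-one; 27 4-methoxybenzoyl chloride
Product: 28 (3R,3aS,8R,8aR)-3a-hydroxy-6,8a-dimethyl-1-oxo-3-(propan-2-yl)-1,2,3,3a,4,5,8,8a-octahydroazulen-8-yl 4-methoxybenzoate (CNP0246512.1)
Conditions: pyridine, DMAP (cat.), CH2Cl2, 0 °C to rt
Reagents that add atoms: none
Why: DMAP-catalysed acylation (nucleophilic catalysis) esterifies the secondary allylic C1 hydroxyl, while the tertiary C6 hydroxyl is too hindered to react.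

**Compound list**

1 | cycloheptane-1,3-dione | O=C1CCCCC(=O)C1 | starting material
2 | 2-methylcycloheptane-1,3-dione | CC1C(=O)CCCCC1=O | intermediate
3 | allyl acetate | C=CCOC(C)=O | starting material
4 | 2-allyl-2-methylcycloheptane-1,3-dione | C=CCC1(C)C(=O)CCCCC1=O | intermediate
5 | (2S,3S)-2-allyl-3-hydroxy-2-methylcycloheptan-1-one | C=CC[C@]1(C)C(=O)CCCC[C@@H]1O | intermediate
6 | (6S,7S)-7-allyl-7-methyl-1,6-bis(triethylsilyloxy)cyclohept-1-ene (not isolated) | C=CC[C@]1(C)C(O[Si](CC)(CC)CC)=CCCC[C@@H]1O[Si](CC)(CC)CC | intermediate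
7 | (6S,7S)-7-allyl-7-methyl-2-(phenylselanyl)-6-(triethylsilyloxy)cycloheptan-1-one, C2 epimers (not isolated) | C=CC[C@]1(C)C(=O)C([Se]c2ccccc2)CCC[C@@H]1O[Si](CC)(CC)CC | intermediate
8 | (6S,7S)-7-allyl-7-methyl-6-(triethylsilyloxy)cyclohept-2-en-1-one | C=CC[C@]1(C)C(=O)C=CCC[C@@H]1O[Si](CC)(CC)CC | intermediate
9 | lithium (6S,7S)-7-allyl-3,7-dimethyl-6-(triethylsilyloxy)cyclohept-1-en-1-olate, C3 epimers (not isolated) | C=CC[C@]1(C)C(O[Li])=CC(C)CC[C@@H]1O[Si](CC)(CC)CC | intermediate
10 | (6S,7S)-7-allyl-3,7-dimethyl-2-(phenylselanyl)-6-(triethylsilyloxy)cycloheptan-1-one, C2/C3 epimers (not isolated) | C=CC[C@]1(C)C(=O)C([Se]c2ccccc2)C(C)CC[C@@H]1O[Si](CC)(CC)CC | intermediate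
11 | (6S,7S)-7-allyl-3,7-dimethyl-6-(triethylsilyloxy)cyclohept-2-en-1-one | C=CC[C@]1(C)C(=O)C=C(C)CC[C@@H]1O[Si](CC)(CC)CC | intermediate
12 | (1R,6S,7R)-7-allyl-3,7-dimethyl-6-(triethylsilyloxy)cyclohept-2-en-1-ol | C=CC[C@]1(C)[C@H](O)C=C(C)CC[C@@H]1O[Si](CC)(CC)CC | intermediate
13 | tert-butyl{[(1R,6S,7S)-7-allyl-3,7-dimethyl-6-(triethylsilyloxy)cyclohept-2-en-1-yl]oxy}dimethylsilane | C=CC[C@]1(C)[C@H](O[Si](C)(C)C(C)(C)C)C=C(C)CC[C@@H]1O[Si](CC)(CC)CC | intermediate
14 | (1S,2S,3R)-2-allyl-3-[(tert-butyldimethylsilyl)oxy]-2,5-dimethylcyclohept-4-en-1-ol | C=CC[C@]1(C)[C@H](O[Si](C)(C)C(C)(C)C)C=C(C)CC[C@@H]1O | intermediate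
15 | (2R,3R)-2-allyl-3-[(tert-butyldimethylsilyl)oxy]-2,5-dimethylcyclohept-4-en-1-one | C=CC[C@]1(C)[C@H](O[Si](C)(C)C(C)(C)C)C=C(C)CCC1=O | intermediate
16 | (2R,3R)-3-[(tert-butyldimethylsilyl)oxy]-2,5-dimethyl-2-(2-oxopropyl)cyclohept-4-en-1-one | CC(=O)C[C@]1(C)[C@H](O[Si](C)(C)C(C)(C)C)C=C(C)CCC1=O | intermediate
17 | (8R,8aS)-8-[(tert-butyldimethylsilyl)oxy]-6,8a-dimethyl-4,5,8,8a-tetrahydroazulen-2(1H)-one | CC(C)(C)[Si](C)(C)O[C@@H]1C=C(C)CCC2=CC(=O)C[C@]12C | intermediate
18 | lithium dienolate of 17 (C8 enolate oxygen, C8=C9; not isolated) | CC(C)(C)[Si](C)(C)O[C@@H]1C=C(C)CCC2=CC(O[Li])=C[C@]12C | intermediate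
19 | (8R,8aS)-8-[(tert-butyldimethylsilyl)oxy]-6,8a-dimethyl-4,5,8,8a-tetrahydroazulen-2-yl trifluoromethanesulfonate | CC(C)(C)[Si](C)(C)O[C@@H]1C=C(C)CCC2=CC(OS(=O)(=O)C(F)(F)F)=C[C@]12C | intermediate
20 | tert-butyl{[(8R,8aS)-6,8a-dimethyl-4,5,8,8a-tetrahydroazulen-8-yl]oxy}dimethylsilane | CC(C)(C)[Si](C)(C)O[C@@H]1C=C(C)CCC2=CC=C[C@]12C | intermediate
21 | dioxygen | O=O | starting material
22 | C6,C9-endoperoxide of 20 (peroxide bridge on the C10-methyl face, C7=C8 alkene; not isolated) | CC(C)(C)[Si](C)(C)O[C@@H]1C=C(C)CC[C@]23OO[C@H](C=C2)[C@]13C | intermediate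
23 | (3aS,8R,8aR)-8-[(tert-butyldimethylsilyl)oxy]-3a-hydroxy-6,8a-dimethyl-3a,4,5,8a-tetrahydroazulen-1(8H)-one | CC(C)(C)[Si](C)(C)O[C@@H]1C=C(C)CC[C@]2(O)C=CC(=O)[C@]12C | intermediate
24 | isopropylmagnesium chloride | CC(C)[Mg]Cl | starting material
25 | (3R,3aS,8R,8aR)-8-[(tert-butyldimethylsilyl)oxy]-3a-hydroxy-6,8a-dimethyl-3-(propan-2-yl)-2,3,3a,4,5,8a-hexahydroazulen-1(8H)-one | CC(C)(C)[Si](C)(C)O[C@@H]1C=C(C)CC[C@]2(O)[C@@H](C(C)C)CC(=O)[C@]12C | intermediate
26 | (3R,3aS,8R,8aR)-3a,8-dihydroxy-6,8a-dimethyl-3-(propan-2-yl)-2,3,3a,4,5,8a-hexahydroazulen-1(8H)-one | O[C@@H]1C=C(C)CC[C@]2(O)[C@@H](C(C)C)CC(=O)[C@]12C | intermediate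
27 | 4-methoxybenzoyl chloride | COc1ccc(cc1)C(Cl)=O | starting material
28 | (3R,3aS,8R,8aR)-3a-hydroxy-6,8a-dimethyl-1-oxo-3-(propan-2-yl)-1,2,3,3a,4,5,8,8a-octahydroazulen-8-yl 4-methoxybenzoate | COc1ccc(C(=O)O[C@@H]2C=C(C)CC[C@]3(O)[C@@H](C(C)C)CC(=O)[C@]23C)cc1 | target

**Step count and risks**

Total step count: 17. Longest linear sequence: 17 steps (1 to 28; the route is fully linear).

Steps most likely to fail:

Step 14. The strained endoperoxide may rearrange thermally (to a bis-epoxide or epoxy-ketone) faster than the amine fragments it, or oxygen may add on both faces of ring A. Fallback: setting out from 20, the photooxygenation is run as before to 22 and the peroxide is reduced in the cold with thiourea in MeOH/CH2Cl2 to the cis-ene-1,4-diol F1. Its secondary allylic C9 hydroxyl is then oxidised with MnO2 in CH2Cl2; the tertiary C6 hydroxyl cannot be oxidised. The route is rejoined at 23.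

Step 15. β-Hydride transfer from the secondary Grignard reagent (reduction of the enone) or 1,2-addition may compete with the directed 1,4-delivery. Fallback: setting out from 23, isopropenylmagnesium bromide, which has no hydride-transfer pathway, is added under the same alkoxide direction to give the C7 isopropenyl ketone F2. Its 1,1-disubstituted alkene is then hydrogenated with RhCl(PPh3)3 and H2, which should leave the trisubstituted C2=C3 alkene. The route is rejoined at 25.

Step 3. Discrimination between the two carbonyls or between the two carbonyl faces may be incomplete; because the C6 carbinol is later oxidised, any trans isomer carried forward would erode the enantiopurity at C10. Fallback: setting out from 4, NaBH4 reduction and removal of the trans isomer give the racemic cis-hydroxy ketone F3. Lipase-catalysed acylation with vinyl acetate (Amano lipase PS) should then convert the (2R,3R)-enantiomer into the acetate F4 and leave the (2S,3S)-alcohol, which is separated. The route is rejoined at 5.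

Further compounds
F1 | step 14 | cis-ene-1,4-diol: C6 and C9 hydroxyls cis on the C10-methyl face, C7=C8 alkene, C1 silyl ether (C1 R, C6 S, C9 R, C10 R) | CC(C)(C)[Si](C)(C)O[C@@H]1C=C(C)CC[C@]2(O)C=C[C@@H](O)[C@]12C
F2 | step 15 | (3R,3aS,8R,8aR)-8-[(tert-butyldimethylsilyl)oxy]-3a-hydroxy-6,8a-dimethyl-3-(prop-1-en-2-yl)-2,3,3a,4,5,8a-hexahydroazulen-1(8H)-one | CC(C)(C)[Si](C)(C)O[C@@H]1C=C(C)CC[C@]2(O)[C@@H](C(C)=C)CC(=O)[C@]12C
F3 | step 3 | racemic cis-2-allyl-3-hydroxy-2-methylcycloheptan-1-one (both enantiomers) | C=CC[C@]1(C)C(=O)CCCC[C@@H]1O.C=CC[C@@]1(C)C(=O)CCCC[C@H]1O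
F4 | step 3 | (1R,2R)-2-allyl-2-methyl-3-oxocycloheptyl acetate | C=CC[C@@]1(C)C(=O)CCCC[C@H]1OC(C)=O
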